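- If E goes in slowly, the reading to watch is [E] against what the step to E2 needs, so I bracketed E.G in epsilon by hand.

| setting | epsilon | zeta | theta | gamma |
|---|---|---|---|---|
| E | 0.10 M (fed, over 15 min) | 0.10 M | 0.10 M | 0.10 M |
| G | 0.200 M | 0.200 M (fed, over 15 min) | 0.200 M (fed, over 4.0 min) | 0.200 M |
| L | 0.0200 M | 0.0200 M | 0.0200 M | 0.0200 M |
| time | 20 min | 20 min | 20 min | 20 min |
| remark | all else is in the flask from the start; the feed brings no volume worth counting | all else is in the flask from the start; the feed brings no volume worth counting | all else is in the flask from the start; the feed brings no volume worth counting | everything together at the start |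

- the flask with the highest amount of E.G, in percent of the E charged ("all alike" if they lie within 1.5 percentage points) (epsilon / zeta / theta / gamma / all alike)
- final E.G, as a percentage of the E charged, in epsilon
- final E.G, as a percentage of the E charged, in zeta
- final E.G, as a percentage of the E charged, in theta
- final E.G, as a percentage of the E charged, in gamma

- a species is counted by the E in it: one E2 counts as two
- a step written with two of one species runs at k times the square of its concentration and takes two of it each time
- run time (epsilon): 20 min

    E + G → E.G, rate k1*[E]^0.5*[G]^0.5 (k1 = 0.011 s⁻¹)
    E + L → E.L (k2 = 5.9 M⁻¹ s⁻¹)
    2 E → E2 (k3 = 1.4 M⁻¹ s⁻¹)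

- I first set the loss to E2 equal to the formation of E.G at full [G]. This gave 0.0146 M, the break-even [E]: above it, the step to E2 consumes E faster than the step to E.G does.
- For the upper limit on [E], I took the feed as passing wholly into E.G at the lowest [G] the charges allow, 0.100 M. This quasi-steady state gave 0.00102 M, which is far below the break-even for full [G].
- Held for the whole feed, with the short tail after the feed left aside, that [E] cost 2.62% of the E as E2. L can take 20.0% of the E, so my lower bound on E.G was 77.4%.
- For the lower limit on [E], I shared the feed between E.G and E.L at full [G] and full [L], leaving aside the step to E2 and the first seconds of the feed, which gave 2.64 × 10⁻⁴ M. Held for the whole feed, that [E] turned L into 15.1% of the E as E.L, so my upper bound on E.G, with those two things left aside, was 84.9%.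
- The forecast chose epsilon, on the ground that “keeping E low favours E.G”, and gave 81% there, with a range from 78% to 84% that lay inside my bracket; it gave 7% for zeta, 9.7% for theta and 21% for gamma.
- The simulation gave epsilon as the best flask, with 81.4%, inside my bracket; zeta gave 6.90%, theta 9.53% and gamma 21.0%.
- In epsilon, [E] read 7.01 × 10⁻⁴ M at 15.0 min, far below the break-even for full [G], and E2 ended at 0.518%. In zeta, half of the turnover to E2 was done by 2.64 s. In zeta, the G fed by then put break-even at 0.00208 M. Even with half of the final E2, the whole of E.L and the whole of E.G taken from the charge, [E] in zeta then stood at no less than 0.0366 M, far above that break-even, and E2 ended at 73.2%. With the step to E2 removed, the gap in E.G between epsilon and zeta shrank from 75 percentage points to 1.9 points.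

All constants are invented; the flask was simulated.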